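## Retrosynthetic overview
1. The right cycloheptene is the last ring, opened by RCM. Its 3‑oxobutyl chain and 1,1‑disubstituted alkene come from a Ru Alder‑ene coupling of a terminal alkyne with 3‑buten‑2‑ol, and the C1–OH comes from a Schenck ene reaction.
2. Key cut: the left cycloheptene and the central spiro‑cyclohexene are disconnected together. This leads to an open enyne lactone, methyl vinyl ketone and the mirror‑image enyne lactone (enyne RCM/CM, then heterochiral Diels–Alder, in one flask).
3. Both enyne lactones come from one allylboronate plus the (S)‑ or (R)‑β‑alkynyl aldehyde, by phosphoric‑acid allylboration and lactonisation.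
4. The aldehydes come from crotonaldehyde and TIPS‑acetylene (Rh conjugate alkynylation, both ligand antipodes). The boronate comes from methyl propiolate, allylMgBr and ICH2Bpin.
5. Ring order: the two butyrolactones, then the left seven‑membered and central six‑membered rings together, then the right seven‑membered ring.

**Numbering:** xanthanolide numbering is used. C1–C15 is the left (diene‑derived) half and primed numbers are the right half. C11/C12/C13 are the lactone α‑carbon, carbonyl and methylene. The target is 1S,5R,7R,8R,10S,7'S,8'S,10'R,11'R, so the right half belongs to the mirror‑image series of the left half.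

**Assumption:** the sense of induction of each chiral catalyst is assigned by analogy with its parent reaction. Both antipodes are used once each, so a reversed sense would only swap them between steps 1/2 and between steps 4/5.

## Route

**Step 1**
Reactants: 1 (E)-crotonaldehyde; 2 (triisopropylsilyl)acetylene
Product: 3 (S)-3-methyl-5-(triisopropylsilyl)pent-4-ynal
Conditions: [Rh(OAc)(C2H4)2]2 (2.5 mol%), (R)-DTBM-SEGPHOS (6 mol%), MeOH, 40 °C
Reagents that add atoms: (triisopropylsilyl)acetylene 2, C#C[Si](C(C)C)(C(C)C)C(C)C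
Why: Rhodium‑catalysed asymmetric conjugate alkynylation of an enal, in which the bulky silyl group suppresses alkyne dimerisation and the bisphosphine shields one enal face, setting C10 as S.

**Step 2**
Reactants: 1 (E)-crotonaldehyde; 2 (triisopropylsilyl)acetylene
Product: 4 (R)-3-methyl-5-(triisopropylsilyl)pent-4-ynal
Conditions: [Rh(OAc)(C2H4)2]2 (2.5 mol%), (S)-DTBM-SEGPHOS (6 mol%), MeOH, 40 °C
Reagents that add atoms: (triisopropylsilyl)acetylene 2, C#C[Si](C(C)C)(C(C)C)C(C)C
Why: The same asymmetric conjugate alkynylation with the antipodal ligand sets C10' as R.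

**Step 3**
Reactants: 5 methyl propiolate; 6 allylmagnesium bromide; 7 2-(iodomethyl)-4,4,5,5-tetramethyl-1,3,2-dioxaborolane
Product: 9 methyl (2E)-2-[(pinacolboryl)methyl]hexa-2,5-dienoate (allyl cis to CH2B), via alkenylcopper 8 (not isolated)
Conditions: 6, CuBr·SMe2 (1.0 equiv), THF, −78 °C; 5, −78 °C, 1 h; then 7, DMPU, −78 → 0 °C
Reagents that add atoms: allylmagnesium bromide 6, C=CC[Mg]Br; 2-(iodomethyl)pinacolboronate 7, ICB1OC(C)(C)C(C)(C)O1
Why: Syn carbocupration of the ynoate followed by stereoretentive alkylation of the alkenylcopper, with the low temperature preventing allenolate scrambling so that allyl ends cis to CH2B (no stereocentre is formed).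

**Step 4**
Reactants: 3 (S)-aldehyde; 9 allylboronate
Product: 12 (4R,5R)-4-allyl-3-methylene-5-[(2S)-2-methylbut-3-yn-1-yl]dihydrofuran-2(3H)-one, via homoallylic pinacol borate 10 (not isolated), via TIPS-alkynyl lactone 11 (not isolated)
Conditions: (S)-TRIP phosphoric acid (10 mol%), 4 Å MS, PhMe, 0 °C → rt, 48 h; then TBAF (1.5 equiv), AcOH (1.5 equiv), THF, 0 °C → rt, same flask
Reagents that add atoms: none
Why: Chiral‑phosphoric‑acid‑catalysed allylboration through a closed chair in which the substituent cis to CH2B sits axial gives the syn adduct, the catalyst chooses the aldehyde face (7R,8R), the borate oxygen closes the cis‑lactone on the methyl ester, and buffered fluoride then removes the silyl group.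

**Step 5**
Reactants: 4 (R)-aldehyde; 9 allylboronate
Product: 15 (4S,5S)-4-allyl-3-methylene-5-[(2R)-2-methylbut-3-yn-1-yl]dihydrofuran-2(3H)-one, via ent-homoallylic pinacol borate 13 (not isolated), via ent-TIPS-alkynyl lactone 14 (not isolated)
Conditions: (R)-TRIP phosphoric acid (10 mol%), 4 Å MS, PhMe, 0 °C → rt, 48 h; then TBAF (1.5 equiv), AcOH (1.5 equiv), THF, 0 °C → rt, same flask
Reagents that add atoms: none
Why: The mirror‑image allylboration/lactonisation/desilylation sets 7'S,8'S by the same chair model with the antipodal acid.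

**Step 6 (key step)**
Reactants: 12 enyne lactone; 16 methyl vinyl ketone; 15 mirror-image enyne lactone
Product: 19 spiro Diels–Alder adduct (3R,5R,7R,8R,10S,7'S,8'S,10'R,11'R), via vinylcycloheptene lactone 17 (not isolated), via (+)-8-epi-xanthatin 18 (not isolated)
Conditions: 16 (8 equiv), second-generation Hoveyda–Grubbs catalyst RuCl2(H2IMes)(=CH-C6H4-2-OiPr) (10 mol%), CH2Cl2 (0.01 M), 40 °C, 12 h; ethyl vinyl ether quench, strip volatiles under vacuum; then 15 (5 equiv, excess recovered), BHT (0.1 equiv), PhMe (2 M), 110 °C, 48 h, same flask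
Reagents that add atoms: methyl vinyl ketone 16, C=CC(C)=O
Why: Domino ring‑closing enyne metathesis/cross metathesis builds the left cycloheptene and its E‑dienone, and an "ortho"‑regioselective thermal Diels–Alder reaction follows in which 15 adds to the diene face opposite C14 and the lactone through its own face anti to both cis substituents, so that for this heterochiral pair only the carbonyl‑endo alignment is geometrically possible, giving 5R and 11'R with H3 cis to H5.

**Step 7**
Reactants: 19 Diels–Alder adduct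
Product: 21 C1 tertiary alcohol (1S) with conjugated C2=C3 acetyl enone, via C1 hydroperoxide 20 (not isolated)
Conditions: O2, tetraphenylporphyrin (1 mol%), white LED, CH2Cl2, −20 °C; then PPh3 (1.1 equiv), 0 °C
Reagents that add atoms: dioxygen, O=O
Why: In the Schenck ene reaction, singlet oxygen attacks the only electron‑rich trisubstituted alkene (terminal alkene, alkyne and methylene lactone are inert) and removes the doubly activated H3 suprafacially, so oxygen lands on C1 on the face of H3 and H5 (1S) while the alkene moves into conjugation, and PPh3 reduces the O–O bond.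

**Step 8**
Reactants: 21 hydroxy enone; 22 3-buten-2-ol (racemic)
Product: 23 RCM precursor with a C1'(=CH2)CH2CH2C(O)CH3 chain on C10'
Conditions: 22 (5 equiv), [CpRu(MeCN)3]PF6 (10 mol%), acetone, rt
Reagents that add atoms: 3-buten-2-ol 22, C=CC(C)O
Why: In the ruthenium‑catalysed alkene–alkyne (Alder‑ene) coupling, the ruthenacyclopentene joins the internal alkyne carbon to the terminal carbon of the allylic alcohol and β‑hydride loss from the carbinol carbon gives the methyl ketone, with no stereocentre touched and 1,1‑disubstituted alkenes and the tertiary alcohol unreactive.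

**Step 9**
Reactants: 23 RCM precursor
Product: 24 target CNP0195550.3
Conditions: second-generation Hoveyda–Grubbs catalyst RuCl2(H2IMes)(=CH-C6H4-2-OiPr) (10 mol%), PhMe (0.002 M), 80 °C
Reagents that add atoms: none
Why: Ring‑closing metathesis of the C7' allyl group with the 1,1‑disubstituted alkene closes the right cycloheptene as the ring‑constrained trisubstituted C1'=C5' alkene, while the methylene lactone and the hindered enone do not react.

## Compound list
1 | (E)-crotonaldehyde | C/C=C/C=O | starting material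
2 | (triisopropylsilyl)acetylene | C#C[Si](C(C)C)(C(C)C)C(C)C | starting material
3 | (S)-3-methyl-5-(triisopropylsilyl)pent-4-ynal | O=CC[C@H](C)C#C[Si](C(C)C)(C(C)C)C(C)C | intermediate
4 | (R)-3-methyl-5-(triisopropylsilyl)pent-4-ynal | O=CC[C@@H](C)C#C[Si](C(C)C)(C(C)C)C(C)C | intermediate
5 | methyl propiolate | C#CC(=O)OC | starting material
6 | allylmagnesium bromide | C=CC[Mg]Br | starting material
7 | 2-(iodomethyl)-4,4,5,5-tetramethyl-1,3,2-dioxaborolane | ICB1OC(C)(C)C(C)(C)O1 | starting material
8 | methyl (Z)-2-cupriohexa-2,5-dienoate (allyl cis to Cu) | C=CC/C=C(\[Cu])C(=O)OC | intermediate (not isolated)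
9 | methyl (2E)-2-[(pinacolboryl)methyl]hexa-2,5-dienoate (allyl cis to CH2B) | C=CC/C=C(\CB1OC(C)(C)C(C)(C)O1)C(=O)OC | intermediate
10 | methyl (3R,4R,6S)-3-allyl-6-methyl-2-methylene-4-(pinacolboryloxy)-8-(triisopropylsilyl)oct-7-ynoate | C=C(C(=O)OC)[C@@H](CC=C)[C@H](OB1OC(C)(C)C(C)(C)O1)C[C@H](C)C#C[Si](C(C)C)(C(C)C)C(C)C | intermediate (not isolated)
11 | (4R,5R)-4-allyl-3-methylene-5-[(2S)-2-methyl-4-(triisopropylsilyl)but-3-yn-1-yl]dihydrofuran-2(3H)-one | C=C1C(=O)O[C@H](C[C@H](C)C#C[Si](C(C)C)(C(C)C)C(C)C)[C@@H]1CC=C | intermediate (not isolated)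
12 | (4R,5R)-4-allyl-3-methylene-5-[(2S)-2-methylbut-3-yn-1-yl]dihydrofuran-2(3H)-one (cis-lactone) | C=C1C(=O)O[C@H](C[C@H](C)C#C)[C@@H]1CC=C | intermediate
13 | methyl (3S,4S,6R)-3-allyl-6-methyl-2-methylene-4-(pinacolboryloxy)-8-(triisopropylsilyl)oct-7-ynoate | C=C(C(=O)OC)[C@H](CC=C)[C@@H](OB1OC(C)(C)C(C)(C)O1)C[C@@H](C)C#C[Si](C(C)C)(C(C)C)C(C)C | intermediate (not isolated)
14 | (4S,5S)-4-allyl-3-methylene-5-[(2R)-2-methyl-4-(triisopropylsilyl)but-3-yn-1-yl]dihydrofuran-2(3H)-one | C=C1C(=O)O[C@@H](C[C@@H](C)C#C[Si](C(C)C)(C(C)C)C(C)C)[C@H]1CC=C | intermediate (not isolated)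
15 | (4S,5S)-4-allyl-3-methylene-5-[(2R)-2-methylbut-3-yn-1-yl]dihydrofuran-2(3H)-one (enantiomer of 12) | C=C1C(=O)O[C@@H](C[C@@H](C)C#C)[C@H]1CC=C | intermediate
16 | methyl vinyl ketone | C=CC(C)=O | starting material
17 | (3aR,7S,8aR)-7-methyl-3-methylene-6-vinyl-3,3a,4,7,8,8a-hexahydro-2H-cyclohepta[b]furan-2-one | C=C1C(=O)O[C@@H]2C[C@H](C)C(C=C)=CC[C@H]12 | intermediate (not isolated)
18 | (+)-8-epi-xanthatin, (3aR,7S,8aR), E-dienone | C=C1C(=O)O[C@@H]2C[C@H](C)C(/C=C/C(C)=O)=CC[C@H]12 | intermediate (not isolated)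
19 | Diels–Alder adduct: C5–C13' and C3–C11' bonds, C1=C2 alkene, H3 cis to H5, spiro-lactone carbonyl cis to C6; right half still carries the C7' allyl and the C10' ethynyl group | C=C1C(=O)O[C@@H]2C[C@H](C)C3=C[C@@H](C(C)=O)[C@]4(C[C@H]3C[C@H]12)C(=O)O[C@@H](C[C@@H](C)C#C)[C@H]4CC=C | intermediate
20 | (1S)-1-hydroperoxide of 19 with C2=C3 enone | C=C1C(=O)O[C@@H]2C[C@H](C)[C@@]3(OO)C=C(C(C)=O)[C@]4(C[C@H]3C[C@H]12)C(=O)O[C@@H](C[C@@H](C)C#C)[C@H]4CC=C | intermediate (not isolated)
21 | (1S)-1-hydroxy enone, OH cis to H5, right half an open enyne | C=C1C(=O)O[C@@H]2C[C@H](C)[C@@]3(O)C=C(C(C)=O)[C@]4(C[C@H]3C[C@H]12)C(=O)O[C@@H](C[C@@H](C)C#C)[C@H]4CC=C | intermediate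
22 | 3-buten-2-ol (racemic) | C=CC(C)O | starting material
23 | RCM precursor: as 21, with C10' bearing C(=CH2)CH2CH2C(O)CH3 | C=C1C(=O)O[C@@H]2C[C@H](C)[C@@]3(O)C=C(C(C)=O)[C@]4(C[C@H]3C[C@H]12)C(=O)O[C@@H](C[C@@H](C)C(=C)CCC(C)=O)[C@H]4CC=C | intermediate
24 | CNP0195550.3 | C=C1C(=O)O[C@@H]2C[C@H](C)[C@@]3(O)C=C(C(C)=O)[C@]4(C[C@H]3C[C@H]12)C(=O)O[C@H]1C[C@@H](C)C(CCC(C)=O)=CC[C@H]14 | target

## Step count
- **Total steps:** 9.
- **Longest linear sequence:** 6 (steps 1 → 4 → 6 → 7 → 8 → 9; the branches through steps 3 or 2/5 are equally long).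

## The three steps most likely to fail

**Step 6.**
- Risk: both Diels–Alder partners are electron‑poor, so the cycloaddition is slow. In addition, 18 carries its own methylene lactone and can homodimerise in competition with 15. Ruthenium that survives the quench would also ring‑close 15.
- Fallback (sets out from 12, returns at 19): remove the competing dienophile.
- Conjugate addition of thiophenol (Et3N, CH2Cl2) gives the α‑(phenylthiomethyl) lactone F1 as C11 epimers.
- The same enyne RCM/CM with 16 gives thio‑masked 8‑epi‑xanthatin F2, which cannot dimerise through that position.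
- Heating F2 with only 1.5 equiv of 15 gives the thio‑masked Diels–Alder adduct F3.
- NaIO4 gives the sulfoxide F4, and its thermal syn elimination (PhMe, 90 °C, CaCO3) restores the methylene lactone, which is 19.

**Step 7.**
- Risk: H3 may sit pseudo‑equatorial next to the quaternary C11'. Singlet oxygen could then abstract H5 instead and give a C2 hydroperoxide.
- Fallback (sets out from 19, returns at 21): mCPBA (NaHCO3, CH2Cl2, 0 °C) epoxidises the only nucleophilic alkene on the face away from the pseudoaxial acetyl group, giving the 1,2‑epoxy ketone F5.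
- Catalytic DBU then deprotonates C3 and opens the C2–O bond (E1cB). This can only place the oxygen on C1 and the alkene at C2=C3, giving 21.

**Step 8.**
- Risk: the branched propargylic carbon may erode the branched/linear ratio, and the C7' allyl group of a second molecule can compete with 22.
- Fallback (sets out from 21, returns at 24, skipping 23 and step 9): enyne RCM/CM with 22 and the second‑generation Hoveyda–Grubbs catalyst closes the right cycloheptene first and gives the dienyl carbinol F6.
- Redox isomerisation of its secondary allylic alcohol (CpRu(PPh3)2Cl, Et3NHPF6, dioxane, 90 °C) gives the saturated 3‑oxobutyl chain. The tertiary C1 alcohol has no carbinol hydrogen and is not affected.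

## Further compounds
F1 | step 6 | α-(phenylthiomethyl) lactone from 12 (C11 epimers) | c1ccccc1SCC1C(=O)O[C@H](C[C@H](C)C#C)[C@@H]1CC=C
F2 | step 6 | thio-masked 8-epi-xanthatin (C11 epimers) | c1ccccc1SCC1C(=O)O[C@@H]2C[C@H](C)C(/C=C/C(C)=O)=CC[C@H]12
F3 | step 6 | thio-masked Diels–Alder adduct (C11 epimers) | c1ccccc1SCC1C(=O)O[C@@H]2C[C@H](C)C3=C[C@@H](C(C)=O)[C@]4(C[C@H]3C[C@H]12)C(=O)O[C@@H](C[C@@H](C)C#C)[C@H]4CC=C
F4 | step 6 | sulfoxide of F3 (C11 and S epimers) | O=S(CC1C(=O)O[C@@H]2C[C@H](C)C3=C[C@@H](C(C)=O)[C@]4(C[C@H]3C[C@H]12)C(=O)O[C@@H](C[C@@H](C)C#C)[C@H]4CC=C)c1ccccc1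
F5 | step 7 | 1,2-epoxy ketone, oxygen on the H5 face | C=C1C(=O)O[C@@H]2C[C@H](C)[C@@]3(O5)[C@H]5[C@@H](C(C)=O)[C@]4(C[C@H]3C[C@H]12)C(=O)O[C@@H](C[C@@H](C)C#C)[C@H]4CC=C
F6 | step 8 | dienyl carbinol with closed right cycloheptene (carbinol epimers) | C=C1C(=O)O[C@@H]2C[C@H](C)[C@@]3(O)C=C(C(C)=O)[C@]4(C[C@H]3C[C@H]12)C(=O)O[C@H]1C[C@@H](C)C(/C=C/C(C)O)=CC[C@H]14
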